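The target holds one open intermediate and one second intermediate, and whatever open intermediate the partner does not bring into target stays open, unless the side step has taken it first.

    open intermediate + second intermediate ⇌ target (K1 = 12 L mol⁻¹, k1 = 0.042 L mol⁻¹ s⁻¹, Ea1 = 63.0 kJ mol⁻¹, ΔH1 = −16.0 kJ mol⁻¹)
    starting material + open intermediate → side product (k2 = 0.0075 L mol⁻¹ s⁻¹, Ea2 = 60.0 kJ mol⁻¹)
    starting material → open intermediate (k3 = 0.0043 s⁻¹, Ea3 = 86.0 kJ mol⁻¹)
    partner → second intermediate (k4 = 0.078 s⁻¹, Ea4 = 87.0 kJ mol⁻¹)
    solid substrate ⇌ starting material, rate k5*(cs5 - [starting material]) while solid is left; crystals form when [starting material] > cs5 (cs5 = 0.46 M, k5 = 0.10 s⁻¹)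
    (constants at 25 °C)

| setting | larch | cedar | ash |
|---|---|---|---|
| solid substrate | 0.80 M | 0.80 M | 0.80 M |
| partner | 0.560 M | 0.560 M | 0.560 M |
| temperature | 55 °C | 25 °C |  |
| time | 50 min | 50 min | 50 min |
| remark |  |  | at 55 °C until 40 min, from then on at 25 °C |

- percentages count the solid substrate that a species holds: one side product counts as two
- solid, in amounts per volume of the solution: solid substrate
- all constants are for 25 °C and move with temperature by the activation energies and enthalpies
- at the start none of the solid substrate is in solution
- what has only dissolved of solid substrate counts as not reacted

1. the flask with the highest amount of open intermediate, in percent of the solid substrate charged ("all alike" if they lie within 1.5 percentage points) (larch / cedar / ash / all alike)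
2. final open intermediate, as a percentage of the solid substrate charged, in larch
3. final open intermediate, as a percentage of the solid substrate charged, in cedar
4. final open intermediate, as a percentage of the solid substrate charged, in ash

I reckoned the end share from the loss to side product and from the balance of the binding step. The partner was charged at 70.0 % of the solid substrate, the smaller charge of the two. Even with the solution held at saturation, the opening of starting material at 25 °C clears the charge in 6.74 min, which is shorter than the 50 min allowed, so I treated each end as a balance.

The share of the charge standing as open intermediate at which the side step takes starting material as fast as the opening does is 71.7 % at 25 °C: the break-even share. At 55 °C it is higher, 187 %.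

I took the mean open intermediate as 0.5 of its end share and called r its ratio to the break-even share. Each side step removes a pair, so the lost share is r doubled, over one plus r. For cedar, assuming no loss gave a loss of 46.6 %, and putting that loss in gave 17.4 %. I took the middle, 32.0 %. For larch the same steps gave 23.3 %, 15.9 % and 19.6 %.

The balance then left 34.9 % open in larch and 21.1 % in cedar. Ash I gave the loss of larch and the balance of 25 °C, since the back step's lifetime there, 4.76 min, is shorter than the last 10.0 min. That left 28.9 %.

The forecast named larch, with 37.5 %, 21 % and 31 % for larch, cedar and ash, holding that “hot conditions lose less because ring-opening outruns the side reaction”.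

The simulation gave 35.6 % in larch, 21.7 % in cedar and 29.6 % in ash, so larch stood highest.

Side product stood at 18.6 % in larch and 30.9 % in cedar after 50.0 min, beside my 19.6 % and 32.0 %. One more flask, like ash but charged with 2.0 M of solid substrate, has a break-even share at 55 °C of 74.8 %. The same steps gave 66.5 % and 18.1 %, with the middle at 42.3 %, and that flask held 39.1 % as side product.

(The rate constants belong to no real substance, and the outcome is calculated.)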